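**Retrosynthetic overview** (prenyl = 3-methylbut-2-enyl, TIPS = triisopropylsilyl, MOM = methoxymethyl)

- The target is 5,7-dihydroxy-3,6,8-triprenyl-2-(2,4,5-trihydroxyphenyl)chromen-4-one. The plan rests on ring A (C4a, C5, C6, C7, C8, C8a): a phloroglucinol with oxygens on C5, C7 and C8a and prenyl groups on C6 and C8, a pattern that prenylation of phloroglucinol gives only in mixtures.
- Ring C is cut last at O1–C2 and C4–C4a: thermal Mentzer condensation of 2,4-diprenylphloroglucinol with a MOM-protected α-prenyl aroylacetate carrying ring B, then MOM removal.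
- Ring A is cut to 2-prenyl-3-siloxycyclobutenone and a prenyl-bearing siloxyalkyne (Danheiser benzannulation). New bonds are C8–C8a and C6–C7; the opened cyclobutenone bond is re-formed as C4a–C8a.
- The cyclobutenone comes from prenylketene and ethoxyethyne, the siloxyalkyne from Kowalski ynolate chemistry. One Johnson–Claisen ester feeds both the ketene and the ring B ketoester.
- Ring order: ring B (purchased), ring A (step 9), ring C (step 14).

Key step: step 9

Remark: the target has no stereocentre, so racemic or diastereomeric intermediates are used as such; the 2-substituted cyclobutane-1,3-dione is drawn as its enol.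

**Route**

Step 1
Reactants: 1 2-methylbut-3-en-2-ol
Product: 3 ethyl 5-methylhex-4-enoate, via mixed ketene acetal 2 (not isolated)
Conditions: MeC(OEt)3 (excess), EtCO2H (cat.), 140 °C, EtOH distilled off
Reagents that add atoms: triethyl orthoacetate, CC(OCC)(OCC)OCC
Why: Johnson–Claisen rearrangement; acid-catalysed exchange and loss of ethanol give the ketene acetal, whose [3,3] shift forms the C–C bond at the alkene terminus and leaves the trisubstituted alkene of a prenyl unit.

Step 2
Reactants: 3 ethyl 5-methylhex-4-enoate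
Product: 4 5-methylhex-4-enoic acid
Conditions: LiOH, THF/H2O, rt; then 1 M HCl to pH 3
Reagents that add atoms: lithium hydroxide, [Li+].[OH-]
Why: ester saponification; the isolated alkene is inert to aqueous base and to brief cold acidification.

Step 3
Reactants: 4 5-methylhex-4-enoic acid
Product: 5 5-methylhex-4-enoyl chloride
Conditions: (COCl)2, DMF (cat.), CH2Cl2, 0 °C → rt; volatiles removed, used crude
Reagents that add atoms: oxalyl chloride, O=C(Cl)C(=O)Cl
Why: acid chloride formation through the chloroiminium catalyst; all by-products are gases.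

Step 4
Reactants: 5 5-methylhex-4-enoyl chloride; 6 ethoxyethyne
Product: 8 3-ethoxy-4-(3-methylbut-2-enyl)cyclobut-2-en-1-one, via prenylketene 7 (not isolated)
Conditions: Et3N, 6 (3 equiv, hexane solution), Et2O, 0 °C → rt, slow addition of 5
Reagents that add atoms: none
Why: dehydrochlorination gives the aldoketene, which is trapped in a ketene–alkoxyalkyne (2+2) cycloaddition; the nucleophilic terminal carbon of 6 bonds to the ketene carbonyl carbon, so ethoxy sits on C3 and prenyl on C4, and excess alkyne with slow addition should suppress ketene dimerization.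

Step 5
Reactants: 8 3-ethoxy-4-(3-methylbut-2-enyl)cyclobut-2-en-1-one
Product: 9 3-hydroxy-2-(3-methylbut-2-enyl)cyclobut-2-en-1-one
Conditions: 1 M aq. HCl, THF, 0 °C → rt, short contact
Reagents that add atoms: water, O
Why: acid hydrolysis of the vinylogous ester; the resulting 2-prenylcyclobutane-1,3-dione should rest as the more substituted, conjugated enol (a vinylogous acid), and cold dilute acid spares the prenyl alkene.

Step 6
Reactants: 9 3-hydroxy-2-(3-methylbut-2-enyl)cyclobut-2-en-1-one
Product: 10 2-(3-methylbut-2-enyl)-3-(triisopropylsilyloxy)cyclobut-2-en-1-one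
Conditions: TIPSOTf, Et3N, CH2Cl2, −78 → 0 °C; anhydrous work-up, used directly
Reagents that add atoms: triisopropylsilyl trifluoromethanesulfonate, CC(C)[Si](OS(=O)(=O)C(F)(F)F)(C(C)C)C(C)C
Why: O-silylation of the vinylogous carboxylate; the anion is delocalized over O–C3–C2(prenyl)–C1–O, so silylation on oxygen fixes the alkene at C2=C3 and leaves C4 as CH2.

Step 7
Reactants: 11 4-methylpent-3-enoic acid
Product: 12 ethyl 4-methylpent-3-enoate
Conditions: EtI, K2CO3, DMF, rt
Reagents that add atoms: iodoethane, CCI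
Why: SN2 O-alkylation of the carboxylate; it avoids Fischer conditions, under which this β,γ-unsaturated acid lactonizes, and the weak base should not move the alkene into conjugation.

Step 8
Reactants: 12 ethyl 4-methylpent-3-enoate
Product: 14 triisopropyl(5-methylhex-4-en-1-ynyloxy)silane, via lithium ynolate 13 (not isolated)
Conditions: CH2Br2, LiTMP (lithium 2,2,6,6-tetramethylpiperidide, 2.2 equiv), THF, −78 °C; n-BuLi, −78 °C → rt; TIPSCl, −78 °C → rt
Reagents that add atoms: dibromomethane, BrCBr; triisopropylsilyl chloride, CC(C)[Si](Cl)(C(C)C)C(C)C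
Why: Kowalski ynolate synthesis; LiCHBr2 adds to the ester, the dibromoketone enolate undergoes bromine–lithium exchange and a carbenoid 1,2-shift of the prenyl-bearing CH2 group to give the ynolate, which the bulky silyl chloride traps on oxygen.

Step 9
Reactants: 10 2-(3-methylbut-2-enyl)-3-(triisopropylsilyloxy)cyclobut-2-en-1-one; 14 triisopropyl(5-methylhex-4-en-1-ynyloxy)silane
Product: 19 2,4-bis(3-methylbut-2-enyl)-3,5-bis(triisopropylsilyloxy)phenol, via vinylketene 15 (not isolated), via 4-vinylcyclobutenone 16 (not isolated), via dienylketene 17 (not isolated), via cyclohexadienone 18 (not isolated)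
Conditions: 14 (1.5 equiv), toluene, 80 → 110 °C, sealed tube, Ar
Reagents that add atoms: none
Why: Proposed new method: a 3-siloxycyclobutenone has not been shown as the vinylketene source, but the cascade is that of the Danheiser benzannulation of 3-alkylcyclobutenones with siloxyalkynes, the closest known reaction. Four-electron electrocyclic opening of the C1–C4 bond of 10 gives vinylketene 15, whose ketene C=C adds the electron-rich alkyne of 14 in a (2+2) cycloaddition to 16, and four-electron opening of 16 gives dienylketene 17. Ring A closes by six-electron electrocyclization of 17, which re-forms the opened bond as C4a–C8a and gives dienone 18; tautomerization to the phenol makes the cascade irreversible. No stereocentre survives, since the quaternary carbon of 16 becomes sp2, and because the opening of 16 is reversible the geometry with ketene and siloxyvinyl group cis, the only one that can cyclize, is drained. The selectivity needed is the regiochemistry of the ketene–alkyne step, secured by the polarized siloxyalkyne: its oxygen-free, prenyl-bearing carbon bonds to the ketene carbonyl carbon (C8–C8a) and its oxygen-bearing carbon to the ketene α-carbon (C6–C7), which fixes the prenyl groups at C6 and C8 and the oxygens at C5, C7 and C8a. The prenyl alkenes are not conjugated with the reacting π system and are tethered too closely to add to either ketene.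

Step 10
Reactants: 19 2,4-bis(3-methylbut-2-enyl)-3,5-bis(triisopropylsilyloxy)phenol
Product: 20 2,4-bis(3-methylbut-2-enyl)benzene-1,3,5-triol
Conditions: Bu4NF, AcOH, THF, 0 °C, Ar; used without storage
Reagents that add atoms: none
Why: fluoride cleavage of the aryl silyl ethers, driven by the Si–F bond; the acetic acid buffer keeps the electron-rich triol protonated and less prone to air oxidation.

Step 11
Reactants: 21 2,4,5-trihydroxybenzaldehyde
Product: 22 2,4,5-tris(methoxymethoxy)benzaldehyde
Conditions: MOMCl, i-Pr2NEt, CH2Cl2, 0 °C → reflux, Ar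
Reagents that add atoms: chloromethyl methyl ether, COCCl
Why: O-alkylation of the three phenols as MOM acetals, which tolerate the strong base, the oxidant and the neutral heating to come and leave in dilute acid.

Step 12
Reactants: 3 ethyl 5-methylhex-4-enoate; 22 2,4,5-tris(methoxymethoxy)benzaldehyde
Product: 24 ethyl 2-{hydroxy[2,4,5-tris(methoxymethoxy)phenyl]methyl}-5-methylhex-4-enoate, via lithium ester enolate 23 (not isolated)
Conditions: LiN(i-Pr)2 (LDA), THF, −78 °C; then 22; AcOH quench at −78 °C
Reagents that add atoms: none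
Why: directed aldol addition of a preformed lithium ester enolate to a non-enolizable aldehyde; the two stereocentres form without control and are both erased later (steps 13 and 14).

Step 13
Reactants: 24 ethyl 2-{hydroxy[2,4,5-tris(methoxymethoxy)phenyl]methyl}-5-methylhex-4-enoate
Product: 25 ethyl 2-(3-methylbut-2-enyl)-3-oxo-3-[2,4,5-tris(methoxymethoxy)phenyl]propanoate
Conditions: Dess–Martin periodinane, NaHCO3, CH2Cl2, 0 °C → rt
Reagents that add atoms: none
Why: Dess–Martin oxidation of the benzylic β-hydroxy ester to the β-ketoester; the buffered, non-acidic medium keeps the MOM acetals and the alkene intact.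

Step 14
Reactants: 20 2,4-bis(3-methylbut-2-enyl)benzene-1,3,5-triol; 25 ethyl 2-(3-methylbut-2-enyl)-3-oxo-3-[2,4,5-tris(methoxymethoxy)phenyl]propanoate
Product: 28 5,7-dihydroxy-3,6,8-tris(3-methylbut-2-enyl)-2-[2,4,5-tris(methoxymethoxy)phenyl]chromen-4-one, via acylketene 26 (not isolated), via aryl diketone 27 (not isolated)
Conditions: 25 (1.5 equiv), neat melt, Ar, microwave, 240 °C, a few minutes, EtOH and H2O vented
Reagents that add atoms: none
Why: Mentzer pyrone synthesis; thermal loss of ethanol gives the acylketene, which acylates the only free ring carbon of the phloroglucinol (C4a, between two hydroxyls), and the o-hydroxyaryl 1,3-diketone cyclodehydrates onto the ring B ketone to close ring C; the mirror symmetry of 20 allows a single flavone, and the acid-free melt disfavours the coumarin pathway.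

Step 15
Reactants: 28 5,7-dihydroxy-3,6,8-tris(3-methylbut-2-enyl)-2-[2,4,5-tris(methoxymethoxy)phenyl]chromen-4-one
Product: 29 5,7-dihydroxy-3,6,8-tris(3-methylbut-2-enyl)-2-(2,4,5-trihydroxyphenyl)chromen-4-one
Conditions: 3 M aq. HCl, MeOH (degassed), 40 °C, Ar
Reagents that add atoms: none
Why: acid-catalysed cleavage of the three aryl MOM acetals by transacetalization with methanol; dilute acid, moderate temperature and exclusion of air are chosen because prenyl groups next to phenols can cyclize to chromans and the trihydroxyphenyl ring oxidizes easily.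

**Compound list**

1 | 2-methylbut-3-en-2-ol | CC(C)(O)C=C | starting material
2 | 1-ethoxy-1-(2-methylbut-3-en-2-yloxy)ethene | C=C(OCC)OC(C)(C)C=C | intermediate
3 | ethyl 5-methylhex-4-enoate | CCOC(=O)CCC=C(C)C | intermediate
4 | 5-methylhex-4-enoic acid | CC(C)=CCCC(=O)O | intermediate
5 | 5-methylhex-4-enoyl chloride | CC(C)=CCCC(=O)Cl | intermediate
6 | ethoxyethyne | CCOC#C | starting material
7 | 5-methylhexa-1,4-dien-1-one (prenylketene) | CC(C)=CCC=C=O | intermediate
8 | 3-ethoxy-4-(3-methylbut-2-enyl)cyclobut-2-en-1-one (racemic) | CCOC1=CC(=O)C1CC=C(C)C | intermediate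
9 | 3-hydroxy-2-(3-methylbut-2-enyl)cyclobut-2-en-1-one | CC(C)=CCC1=C(O)CC1=O | intermediate
10 | 2-(3-methylbut-2-enyl)-3-(triisopropylsilyloxy)cyclobut-2-en-1-one | CC(C)=CCC1=C(O[Si](C(C)C)(C(C)C)C(C)C)CC1=O | intermediate
11 | 4-methylpent-3-enoic acid | CC(C)=CCC(=O)O | starting material
12 | ethyl 4-methylpent-3-enoate | CCOC(=O)CC=C(C)C | intermediate
13 | lithium 5-methylhex-4-en-1-yn-1-olate | [Li+].[O-]C#CCC=C(C)C | intermediate
14 | triisopropyl(5-methylhex-4-en-1-ynyloxy)silane | CC(C)=CCC#CO[Si](C(C)C)(C(C)C)C(C)C | intermediate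
15 | 2-(3-methylbut-2-enyl)-3-(triisopropylsilyloxy)buta-1,3-dien-1-one | CC(C)=CCC(=C=O)C(=C)O[Si](C(C)C)(C(C)C)C(C)C | intermediate
16 | 2,4-bis(3-methylbut-2-enyl)-3-(triisopropylsilyloxy)-4-[1-(triisopropylsilyloxy)ethenyl]cyclobut-2-en-1-one (racemic) | O=C1C(CC=C(C)C)=C(O[Si](C(C)C)(C(C)C)C(C)C)C1(CC=C(C)C)C(=C)O[Si](C(C)C)(C(C)C)C(C)C | intermediate
17 | (3E)-2,4-bis(3-methylbut-2-enyl)-3,5-bis(triisopropylsilyloxy)hexa-1,3,5-trien-1-one | O=C=C(CC=C(C)C)/C(O[Si](C(C)C)(C(C)C)C(C)C)=C(/CC=C(C)C)C(=C)O[Si](C(C)C)(C(C)C)C(C)C | intermediate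
18 | 2,4-bis(3-methylbut-2-enyl)-3,5-bis(triisopropylsilyloxy)cyclohexa-2,4-dien-1-one | O=C1CC(O[Si](C(C)C)(C(C)C)C(C)C)=C(CC=C(C)C)C(O[Si](C(C)C)(C(C)C)C(C)C)=C1CC=C(C)C | intermediate
19 | 2,4-bis(3-methylbut-2-enyl)-3,5-bis(triisopropylsilyloxy)phenol | Oc1cc(O[Si](C(C)C)(C(C)C)C(C)C)c(CC=C(C)C)c(O[Si](C(C)C)(C(C)C)C(C)C)c1CC=C(C)C | intermediate
20 | 2,4-bis(3-methylbut-2-enyl)benzene-1,3,5-triol | Oc1cc(O)c(CC=C(C)C)c(O)c1CC=C(C)C | intermediate
21 | 2,4,5-trihydroxybenzaldehyde | O=Cc1cc(O)c(O)cc1O | starting material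
22 | 2,4,5-tris(methoxymethoxy)benzaldehyde | O=Cc1cc(OCOC)c(OCOC)cc1OCOC | intermediate
23 | lithium 1-ethoxy-5-methylhexa-1,4-dien-1-olate (enolate of 3, geometry not relevant) | [Li+].[O-]C(OCC)=CCC=C(C)C | intermediate
24 | ethyl 2-{hydroxy[2,4,5-tris(methoxymethoxy)phenyl]methyl}-5-methylhex-4-enoate (mixture of racemic diastereomers) | CCOC(=O)C(CC=C(C)C)C(O)c1cc(OCOC)c(OCOC)cc1OCOC | intermediate
25 | ethyl 2-(3-methylbut-2-enyl)-3-oxo-3-[2,4,5-tris(methoxymethoxy)phenyl]propanoate (racemic) | CCOC(=O)C(CC=C(C)C)C(=O)c1cc(OCOC)c(OCOC)cc1OCOC | intermediate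
26 | 5-methyl-2-[2,4,5-tris(methoxymethoxy)benzoyl]hexa-1,4-dien-1-one | CC(C)=CCC(=C=O)C(=O)c1cc(OCOC)c(OCOC)cc1OCOC | intermediate
27 | 2-(3-methylbut-2-enyl)-1-[2,4,6-trihydroxy-3,5-bis(3-methylbut-2-enyl)phenyl]-3-[2,4,5-tris(methoxymethoxy)phenyl]propane-1,3-dione (racemic) | CC(C)=CCc1c(O)c(CC=C(C)C)c(O)c(C(=O)C(CC=C(C)C)C(=O)c2cc(OCOC)c(OCOC)cc2OCOC)c1O | intermediate
28 | 5,7-dihydroxy-3,6,8-tris(3-methylbut-2-enyl)-2-[2,4,5-tris(methoxymethoxy)phenyl]chromen-4-one | CC(C)=CCc1c(O)c(CC=C(C)C)c2oc(-c3cc(OCOC)c(OCOC)cc3OCOC)c(CC=C(C)C)c(=O)c2c1O | intermediate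
29 | 5,7-dihydroxy-3,6,8-tris(3-methylbut-2-enyl)-2-(2,4,5-trihydroxyphenyl)chromen-4-one | CC(C)=CCc1c(O)c(CC=C(C)C)c2oc(-c3cc(O)c(O)cc3O)c(CC=C(C)C)c(=O)c2c1O | target

**Step count and risks**

Total step count: 15. Longest linear sequence: 10 steps (steps 1–6, 9, 10, 14, 15).

Steps most likely to fail:

1. Step 9 (Proposed new method). The donor-stabilized 3-siloxycyclobutenone may open only at temperatures where the siloxyalkyne rearranges by 1,3-silyl shift to a silylketene or where the vinylketene dimerizes, so the cascade may stall before ring closure. Fallback by known chemistry, setting out from 1 and returning at 20: commercial benzene-1,3,5-triol (Oc1cc(O)cc(O)c1) would be C-prenylated with alcohol 1 and BF3·OEt2 in dioxane at rt (Friedel–Crafts alkylation through the dimethylallyl cation). This would give first 2-(3-methylbut-2-enyl)benzene-1,3,5-triol F1 and, with a second equivalent of 1, triol 20, to be separated by chromatography from tri-prenylated and chroman by-products. Since the three ring positions of phloroglucinol are equivalent, 2,4-dialkylation is the only C,C-diprenyl pattern; the route would continue at step 14.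

2. Step 14. At 240 °C the ortho-prenylphenol units may cyclize to chromans, the MOM group ortho to the ketone may be lost (opening a path to a 4-hydroxycoumarin), or acylation may stop at oxygen without the shift to carbon. Fallback setting out from 19 and returning at 28 (diketone route of the Baker–Venkataraman type):
   - Phenol 19 would be formylated at its only free ring position with MgCl2, Et3N and paraformaldehyde in MeCN (Casnati–Skattebøl ortho-formylation) to give 2-hydroxy-3,5-bis(3-methylbut-2-enyl)-4,6-bis(triisopropylsilyloxy)benzaldehyde F2.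
   - Addition of 4-methylpent-3-enylmagnesium bromide would give the carbinol 1-[2-hydroxy-3,5-bis(3-methylbut-2-enyl)-4,6-bis(triisopropylsilyloxy)phenyl]-5-methylhex-4-en-1-ol F3, and MnO2 would oxidize it to the aryl ketone 1-[2-hydroxy-3,5-bis(3-methylbut-2-enyl)-4,6-bis(triisopropylsilyloxy)phenyl]-5-methylhex-4-en-1-one F4.
   - The phenoxide–enolate dianion of F4 (LiN(SiMe3)2, THF, −78 °C) would add to aldehyde 22 to give the aldol 3-hydroxy-1-[2-hydroxy-3,5-bis(3-methylbut-2-enyl)-4,6-bis(triisopropylsilyloxy)phenyl]-2-(3-methylbut-2-enyl)-3-[2,4,5-tris(methoxymethoxy)phenyl]propan-1-one F5.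
   - Dess–Martin oxidation would give the diketone 1-[2-hydroxy-3,5-bis(3-methylbut-2-enyl)-4,6-bis(triisopropylsilyloxy)phenyl]-2-(3-methylbut-2-enyl)-3-[2,4,5-tris(methoxymethoxy)phenyl]propane-1,3-dione F6.
   - Cyclodehydration through the free hydroxyl (NaOAc, AcOH, 80 °C) would close ring C to 3,6,8-tris(3-methylbut-2-enyl)-5,7-bis(triisopropylsilyloxy)-2-[2,4,5-tris(methoxymethoxy)phenyl]chromen-4-one F7, and Bu4NF/AcOH would remove the silyl groups to deliver 28 for step 15.

3. Step 8. The α-CH2 of the β,γ-unsaturated ester is doubly activated, so deprotonation by LiCHBr2 or the lithium amide may outrun carbonyl addition, returning ester or moving the alkene into conjugation. Fallback setting out from 12 and returning at ynolate 13: ester 12 would be reduced with i-Bu2AlH at −78 °C to 4-methylpent-3-enal F8 and converted with CBr4/PPh3 (Corey–Fuchs) into 1,1-dibromo-5-methylhexa-1,4-diene F9. Treatment with n-BuLi (2 equiv) would give lithium 5-methylhex-4-en-1-yn-1-ide F10. Oxidation of this acetylide with t-BuOOLi (from t-BuOOH and LiN(SiMe3)2, −78 → 0 °C) would give ynolate 13, to be silylated on oxygen as in step 8 to 14.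

**Further compounds**

F1 | step 9 | 2-(3-methylbut-2-enyl)benzene-1,3,5-triol | CC(C)=CCc1c(O)cc(O)cc1O
F2 | step 14 | 2-hydroxy-3,5-bis(3-methylbut-2-enyl)-4,6-bis(triisopropylsilyloxy)benzaldehyde | O=Cc1c(O)c(CC=C(C)C)c(O[Si](C(C)C)(C(C)C)C(C)C)c(CC=C(C)C)c1O[Si](C(C)C)(C(C)C)C(C)C
F3 | step 14 | 1-[2-hydroxy-3,5-bis(3-methylbut-2-enyl)-4,6-bis(triisopropylsilyloxy)phenyl]-5-methylhex-4-en-1-ol (racemic) | CC(C)=CCCC(O)c1c(O)c(CC=C(C)C)c(O[Si](C(C)C)(C(C)C)C(C)C)c(CC=C(C)C)c1O[Si](C(C)C)(C(C)C)C(C)C
F4 | step 14 | 1-[2-hydroxy-3,5-bis(3-methylbut-2-enyl)-4,6-bis(triisopropylsilyloxy)phenyl]-5-methylhex-4-en-1-one | CC(C)=CCCC(=O)c1c(O)c(CC=C(C)C)c(O[Si](C(C)C)(C(C)C)C(C)C)c(CC=C(C)C)c1O[Si](C(C)C)(C(C)C)C(C)C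
F5 | step 14 | 3-hydroxy-1-[2-hydroxy-3,5-bis(3-methylbut-2-enyl)-4,6-bis(triisopropylsilyloxy)phenyl]-2-(3-methylbut-2-enyl)-3-[2,4,5-tris(methoxymethoxy)phenyl]propan-1-one (mixture of racemic diastereomers) | CC(C)=CCC(C(O)c1cc(OCOC)c(OCOC)cc1OCOC)C(=O)c1c(O)c(CC=C(C)C)c(O[Si](C(C)C)(C(C)C)C(C)C)c(CC=C(C)C)c1O[Si](C(C)C)(C(C)C)C(C)C
F6 | step 14 | 1-[2-hydroxy-3,5-bis(3-methylbut-2-enyl)-4,6-bis(triisopropylsilyloxy)phenyl]-2-(3-methylbut-2-enyl)-3-[2,4,5-tris(methoxymethoxy)phenyl]propane-1,3-dione (racemic) | CC(C)=CCC(C(=O)c1cc(OCOC)c(OCOC)cc1OCOC)C(=O)c1c(O)c(CC=C(C)C)c(O[Si](C(C)C)(C(C)C)C(C)C)c(CC=C(C)C)c1O[Si](C(C)C)(C(C)C)C(C)C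
F7 | step 14 | 3,6,8-tris(3-methylbut-2-enyl)-5,7-bis(triisopropylsilyloxy)-2-[2,4,5-tris(methoxymethoxy)phenyl]chromen-4-one | CC(C)=CCc1c(O[Si](C(C)C)(C(C)C)C(C)C)c(CC=C(C)C)c2oc(-c3cc(OCOC)c(OCOC)cc3OCOC)c(CC=C(C)C)c(=O)c2c1O[Si](C(C)C)(C(C)C)C(C)C
F8 | step 8 | 4-methylpent-3-enal | CC(C)=CCC=O
F9 | step 8 | 1,1-dibromo-5-methylhexa-1,4-diene | CC(C)=CCC=C(Br)Br
F10 | step 8 | lithium 5-methylhex-4-en-1-yn-1-ide | [Li+].[C-]#CCC=C(C)C
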